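## Retrosynthetic overview

- **Feature:** in ring C, O1 and the carbonyl carbon C4 are attached to the neighbouring ring A carbons C8a and C4a, and the C5 oxygen stands next to C4a. Cutting O1–C8a and C4a–C4 leaves a ring A aryne (C4a≡C8a, polarised by the C5 oxygen) and a C2–C3–C4 β-oxy ester that carries ring B and the only stereocentre.
- **Ring order:** rings A and B are bought as benzene rings. Ring C is the only ring made, in one aryne O-arylation/acyl-capture annulation, and two MOM ethers are removed last.
- **Aryne precursor:** methyl 2,4,6-trihydroxybenzoate (ester parked on the future C4a) → double C-prenylation → 7-O-methylation → mono-MOM → saponification/decarboxylation → bromination → retro-Brook silylation/triflation.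
- **β-Oxy ester:** 4-hydroxyacetophenone → MOM ether → Claisen condensation with dimethyl carbonate → asymmetric transfer hydrogenation (sets C2 as S) → O-TMS ether, the proton-free form of the alkoxide.

Key step: step 12

Remark: the stereocentre in the given SMILES is C2 with (S) configuration. Prenyl means 3-methylbut-2-en-1-yl. Flavanone numbering (O1, C2, C3, C4, C4a, C5 to C8, C8a) is used for these atoms in the precursors as well.

## Route

Step 1
Reactants: 1 methyl 2,4,6-trihydroxybenzoate; 2 prenyl bromide (1-bromo-3-methylbut-2-ene)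
Product: 3 methyl 2,4,6-trihydroxy-3,5-bis(3-methylbut-2-en-1-yl)benzoate
Conditions: 2 (2.1 equiv), KOH (2.2 equiv), H2O, 0 °C to rt, N2
Reagents that add atoms: prenyl bromide (2), CC(C)=CCBr
Why: C-alkylation of an ambident phenoxide (the aqueous-base prenylation known for acylphloroglucinols), in which water solvates the oxygens so that the soft allylic bromide is attacked by ring carbon in an SN2 reaction, and because the ester occupies the future C4a only the two C–H positions, the future C6 and C8, can take a prenyl group.

Step 2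
Reactants: 3 methyl 2,4,6-trihydroxy-3,5-bis(3-methylbut-2-en-1-yl)benzoate
Product: 4 methyl 2,6-dihydroxy-4-methoxy-3,5-bis(3-methylbut-2-en-1-yl)benzoate
Conditions: Me2SO4 (1.05 equiv), K2CO3 (1.1 equiv), acetone, rt, N2
Reagents that add atoms: dimethyl sulfate, COS(=O)(=O)OC
Why: Williamson-type O-methylation, in which the 4-OH is the most acidic hydroxyl and the only one not hydrogen-bonded to the ester, so one equivalent of the hard electrophile should methylate it alone and give the future 7-OMe.

Step 3
Reactants: 4 methyl 2,6-dihydroxy-4-methoxy-3,5-bis(3-methylbut-2-en-1-yl)benzoate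
Product: 5 methyl 2-hydroxy-4-methoxy-6-(methoxymethoxy)-3,5-bis(3-methylbut-2-en-1-yl)benzoate
Conditions: MOMCl (1.1 equiv), i-Pr2NEt, CH2Cl2, 0 °C to rt
Reagents that add atoms: chloromethyl methyl ether (MOMCl), COCCl
Why: MOM protection by O-alkylation, in which capping one of the two equivalent ortho hydroxyls leaves the other locked in a strong hydrogen bond to the ester carbonyl and much less reactive, so the symmetric diol should be desymmetrised without a statistical mixture.

Step 4
Reactants: 5 methyl 2-hydroxy-4-methoxy-6-(methoxymethoxy)-3,5-bis(3-methylbut-2-en-1-yl)benzoate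
Product: 7 3-methoxy-5-(methoxymethoxy)-2,4-bis(3-methylbut-2-en-1-yl)phenol, via potassium carboxylate 6 (not isolated)
Conditions: KOH (6 equiv), EtOH/H2O 2:1, reflux; aq NH4Cl work-up
Reagents that add atoms: none
Why: Saponification followed by protodecarboxylation of an electron-rich salicylate, in which the carboxylate-bearing carbon is ortho to a phenoxide and para to a methoxy group and is therefore protonated easily with loss of CO2, while the MOM ether, methyl ether and prenyl groups are inert to aqueous base.

Step 5
Reactants: 7 3-methoxy-5-(methoxymethoxy)-2,4-bis(3-methylbut-2-en-1-yl)phenol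
Product: 8 2-bromo-5-methoxy-3-(methoxymethoxy)-4,6-bis(3-methylbut-2-en-1-yl)phenol
Conditions: NBS (1.0 equiv), i-Pr2NH (10 mol %), CH2Cl2, −40 °C, dark
Reagents that add atoms: N-bromosuccinimide, O=C1CCC(=O)N1Br
Why: Electrophilic aromatic bromination, in which the single free ring position (future C4a) is ortho to OH and OMOM and para to OMe and should outrun the trisubstituted alkenes at low temperature, helped by amine-mediated delivery of bromine to the position ortho to the phenol.

Step 6
Reactants: 8 2-bromo-5-methoxy-3-(methoxymethoxy)-4,6-bis(3-methylbut-2-en-1-yl)phenol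
Product: 9 [2-bromo-5-methoxy-3-(methoxymethoxy)-4,6-bis(3-methylbut-2-en-1-yl)phenoxy]trimethylsilane
Conditions: HMDS (1.0 equiv), THF, reflux; evaporation
Reagents that add atoms: hexamethyldisilazane, C[Si](C)(C)N[Si](C)(C)C
Why: O-silylation of a phenol with HMDS, which gives only a volatile by-product so that the moisture-sensitive silyl ether can be carried on after evaporation.

Step 7
Reactants: 9 [2-bromo-5-methoxy-3-(methoxymethoxy)-4,6-bis(3-methylbut-2-en-1-yl)phenoxy]trimethylsilane
Product: 12 3-methoxy-5-(methoxymethoxy)-2,4-bis(3-methylbut-2-en-1-yl)-6-(trimethylsilyl)phenyl trifluoromethanesulfonate, via aryllithium 10 (not isolated), via lithium phenoxide 11 (not isolated)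
Conditions: n-BuLi (1.05 equiv), THF, −78 °C; then Tf2O (1.2 equiv), −78 to 0 °C; aq NaHCO3
Reagents that add atoms: trifluoromethanesulfonic anhydride, O=S(=O)(OS(=O)(=O)C(F)(F)F)C(F)(F)F
Why: Bromine–lithium exchange is faster than deprotonation of the benzylic-allylic CH2 groups, aryllithium 10 takes the neighbouring silyl group in a retro-Brook 1,3-shift from O to C, and phenoxide 11 is triflated in the same flask, which is the standard entry to ortho-silylaryl triflates.

Step 8
Reactants: 13 4-hydroxyacetophenone
Product: 14 1-[4-(methoxymethoxy)phenyl]ethan-1-one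
Conditions: MOMCl (1.2 equiv), i-Pr2NEt, CH2Cl2, 0 °C to rt
Reagents that add atoms: chloromethyl methyl ether (MOMCl), COCCl
Why: MOM protection of the phenol by O-alkylation, giving a group that tolerates NaH, transfer hydrogenation and fluoride and leaves together with the C5 MOM group in the last step.

Step 9
Reactants: 14 1-[4-(methoxymethoxy)phenyl]ethan-1-one; 15 dimethyl carbonate
Product: 16 methyl 3-[4-(methoxymethoxy)phenyl]-3-oxopropanoate
Conditions: NaH (2.0 equiv), 15 (3 equiv), THF, reflux; AcOH quench
Reagents that add atoms: dimethyl carbonate (15), COC(=O)OC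
Why: Crossed Claisen condensation of the methyl ketone enolate with a non-enolisable carbonate, driven by irreversible deprotonation of the β-keto ester.

Step 10
Reactants: 16 methyl 3-[4-(methoxymethoxy)phenyl]-3-oxopropanoate
Product: 17 methyl (3S)-3-hydroxy-3-[4-(methoxymethoxy)phenyl]propanoate
Conditions: RuCl(p-cymene)[(S,S)-TsDPEN] (1 mol %), HCO2H/Et3N 5:2, EtOAc, 30 °C
Reagents that add atoms: none
Why: Noyori-type asymmetric transfer hydrogenation, in which the (S,S)-TsDPEN ruthenium hydride delivers hydrogen to the ketone face fixed by the C–H/π contact between the aryl group and the cymene ligand and should give the (3S)-alcohol (future C2), in a medium mild enough to spare the MOM ether and the solvolysis-prone p-alkoxybenzylic alcohol.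

Step 11
Reactants: 17 methyl (3S)-3-hydroxy-3-[4-(methoxymethoxy)phenyl]propanoate
Product: 18 methyl (3S)-3-[4-(methoxymethoxy)phenyl]-3-[(trimethylsilyl)oxy]propanoate
Conditions: TMSCl (1.2 equiv), imidazole, CH2Cl2, 0 °C; filtration through neutral Al2O3
Reagents that add atoms: chlorotrimethylsilane, C[Si](C)(C)Cl
Why: Standard O-silylation of a secondary alcohol that touches neither the stereocentre nor the ester and turns the alcohol into a proton-free alkoxide source for step 12.

Step 12
Reactants: 12 3-methoxy-5-(methoxymethoxy)-2,4-bis(3-methylbut-2-en-1-yl)-6-(trimethylsilyl)phenyl trifluoromethanesulfonate; 18 methyl (3S)-3-[4-(methoxymethoxy)phenyl]-3-[(trimethylsilyl)oxy]propanoate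
Product: 22 (2S)-7-methoxy-5-(methoxymethoxy)-2-[4-(methoxymethoxy)phenyl]-6,8-bis(3-methylbut-2-en-1-yl)chroman-4-one, via aryne 19 (not isolated), via caesium alkoxide 20 (not isolated), via aryl anion 21 (not isolated)
Conditions: 12 (1 equiv), 18 (1.5 equiv), CsF (1.1 equiv), 18-crown-6 (1.1 equiv), 4 Å MS, THF, 0 °C to rt; pH 7 phosphate buffer
Reagents that add atoms: none
Why: Proposed new method: fluoride removes the silyl group on C4a of 12 and triflate leaves from C8a to give aryne 19, fluoride (and later the expelled methoxide) takes the O-silyl group of 18 to give alkoxide 20, and 20 adds through oxygen at C8a, after which the C4a carbanion 21 attacks the ester carbonyl and expels methoxide, so that O1–C8a and C4a–C4 form in one operation. The closest known reaction type is the CsF-triggered annulation of arynes with salicylate esters to xanthones (nucleophilic addition followed by intramolecular acyl capture), which has not been shown for an aliphatic β-oxy ester. Ring C closes in the 6-exo-trig mode through C4a, C8a, O1, C2, C3 and C4. No stereocentre is created, because C2 is C3 of 18 and keeps its (S) configuration as neither its C–O nor its C–H bond is touched. The step needs O-attack at C8a and not at C4a, and the σ-withdrawing C5 OMOM group secures this by distorting the aryne so that C8a is the more linear, electrophilic end and the charge builds up at C4a next to oxygen, against the modest steric bias of the C8 prenyl group. The free alcohol 17 is not used because CsF cannot deprotonate it and its O–H would protonate C4a to leave an open aryl ether, whereas with 18 in THF no proton source is present and the released methoxide is consumed as MeOSiMe3 while freeing the next alkoxide, so that with a near-stoichiometric charge of fluoride little base remains to open the flavanone by retro-oxa-Michael reaction.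

Step 13
Reactants: 22 (2S)-7-methoxy-5-(methoxymethoxy)-2-[4-(methoxymethoxy)phenyl]-6,8-bis(3-methylbut-2-en-1-yl)chroman-4-one
Product: 23 (2S)-5-hydroxy-2-(4-hydroxyphenyl)-7-methoxy-6,8-bis(3-methylbut-2-en-1-yl)chroman-4-one (CNP0121058.1)
Conditions: HCl (1 M), MeOH/H2O, rt to 40 °C
Reagents that add atoms: none
Why: Acid-catalysed acetal exchange with methanol removes both aryl MOM ethers under conditions that should be too mild to add the freed 5-OH to the C6 prenyl group and, being non-basic, cannot epimerise C2 through the chalcone.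

## Compound list

| No. | Name | SMILES | Role |
|---|---|---|---|
| 1 | methyl 2,4,6-trihydroxybenzoate | COC(=O)c1c(O)cc(O)cc1O | starting material |
| 2 | prenyl bromide (1-bromo-3-methylbut-2-ene) | CC(C)=CCBr | starting material |
| 3 | methyl 2,4,6-trihydroxy-3,5-bis(3-methylbut-2-en-1-yl)benzoate | COC(=O)c1c(O)c(CC=C(C)C)c(O)c(CC=C(C)C)c1O | intermediate |
| 4 | methyl 2,6-dihydroxy-4-methoxy-3,5-bis(3-methylbut-2-en-1-yl)benzoate | COC(=O)c1c(O)c(CC=C(C)C)c(OC)c(CC=C(C)C)c1O | intermediate |
| 5 | methyl 2-hydroxy-4-methoxy-6-(methoxymethoxy)-3,5-bis(3-methylbut-2-en-1-yl)benzoate | COC(=O)c1c(O)c(CC=C(C)C)c(OC)c(CC=C(C)C)c1OCOC | intermediate |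
| 6 | potassium 2-hydroxy-4-methoxy-6-(methoxymethoxy)-3,5-bis(3-methylbut-2-en-1-yl)benzoate | [K+].[O-]C(=O)c1c(O)c(CC=C(C)C)c(OC)c(CC=C(C)C)c1OCOC | intermediate |
| 7 | 3-methoxy-5-(methoxymethoxy)-2,4-bis(3-methylbut-2-en-1-yl)phenol | COCOc1cc(O)c(CC=C(C)C)c(OC)c1CC=C(C)C | intermediate |
| 8 | 2-bromo-5-methoxy-3-(methoxymethoxy)-4,6-bis(3-methylbut-2-en-1-yl)phenol | COCOc1c(Br)c(O)c(CC=C(C)C)c(OC)c1CC=C(C)C | intermediate |
| 9 | [2-bromo-5-methoxy-3-(methoxymethoxy)-4,6-bis(3-methylbut-2-en-1-yl)phenoxy]trimethylsilane | COCOc1c(Br)c(O[Si](C)(C)C)c(CC=C(C)C)c(OC)c1CC=C(C)C | intermediate |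
| 10 | {4-methoxy-2-(methoxymethoxy)-3,5-bis(3-methylbut-2-en-1-yl)-6-[(trimethylsilyl)oxy]phenyl}lithium | [Li]c1c(OCOC)c(CC=C(C)C)c(OC)c(CC=C(C)C)c1O[Si](C)(C)C | intermediate |
| 11 | lithium 3-methoxy-5-(methoxymethoxy)-2,4-bis(3-methylbut-2-en-1-yl)-6-(trimethylsilyl)phenoxide | [Li+].[O-]c1c(CC=C(C)C)c(OC)c(CC=C(C)C)c(OCOC)c1[Si](C)(C)C | intermediate |
| 12 | 3-methoxy-5-(methoxymethoxy)-2,4-bis(3-methylbut-2-en-1-yl)-6-(trimethylsilyl)phenyl trifluoromethanesulfonate | C[Si](C)(C)c1c(OCOC)c(CC=C(C)C)c(OC)c(CC=C(C)C)c1OS(=O)(=O)C(F)(F)F | intermediate |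
| 13 | 4-hydroxyacetophenone | CC(=O)c1ccc(O)cc1 | starting material |
| 14 | 1-[4-(methoxymethoxy)phenyl]ethan-1-one | CC(=O)c1ccc(OCOC)cc1 | intermediate |
| 15 | dimethyl carbonate | COC(=O)OC | starting material |
| 16 | methyl 3-[4-(methoxymethoxy)phenyl]-3-oxopropanoate | COC(=O)CC(=O)c1ccc(OCOC)cc1 | intermediate |
| 17 | methyl (3S)-3-hydroxy-3-[4-(methoxymethoxy)phenyl]propanoate | COC(=O)C[C@H](O)c1ccc(OCOC)cc1 | intermediate |
| 18 | methyl (3S)-3-[4-(methoxymethoxy)phenyl]-3-[(trimethylsilyl)oxy]propanoate | COC(=O)C[C@H](O[Si](C)(C)C)c1ccc(OCOC)cc1 | intermediate |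
| 19 | 1,2-didehydro-5-methoxy-3-(methoxymethoxy)-4,6-bis(3-methylbut-2-en-1-yl)benzene (aryne C4a≡C8a) | COCOC1=C(CC=C(C)C)C(OC)=C(CC=C(C)C)C#C1 | intermediate |
| 20 | caesium (1S)-3-methoxy-1-[4-(methoxymethoxy)phenyl]-3-oxopropan-1-olate | [Cs+].COC(=O)C[C@H]([O-])c1ccc(OCOC)cc1 | intermediate |
| 21 | caesium salt of the C4a aryl anion of methyl (3S)-3-[3-methoxy-5-(methoxymethoxy)-2,4-bis(3-methylbut-2-en-1-yl)phenoxy]-3-[4-(methoxymethoxy)phenyl]propanoate | [Cs+].COC(=O)C[C@H](Oc1[c-]c(OCOC)c(CC=C(C)C)c(OC)c1CC=C(C)C)c1ccc(OCOC)cc1 | intermediate |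
| 22 | (2S)-7-methoxy-5-(methoxymethoxy)-2-[4-(methoxymethoxy)phenyl]-6,8-bis(3-methylbut-2-en-1-yl)chroman-4-one | COc1c(CC=C(C)C)c(OCOC)c2c(c1CC=C(C)C)O[C@H](c1ccc(OCOC)cc1)CC2=O | intermediate |
| 23 | (2S)-5-hydroxy-2-(4-hydroxyphenyl)-7-methoxy-6,8-bis(3-methylbut-2-en-1-yl)chroman-4-one | COc1c(CC=C(C)C)c(O)c2c(c1CC=C(C)C)O[C@H](c1ccc(O)cc1)CC2=O | target |

## Step count and risks

Total step count: 13 steps.
Longest linear sequence: 9 steps (steps 1 to 7, 12 and 13). The side-chain branch (steps 8 to 11) joins at step 12.

**1. Step 12 (the proposed method).** Several processes could defeat it: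
- The C4a carbanion may capture a proton before acyl transfer.
- The alkoxide may undergo retro-aldol cleavage or β-elimination before it meets the aryne.
- The aryne may be consumed in ene-type reactions with prenyl groups of a second molecule.
- Residual base may open ring C, with erosion of the enantiomeric purity.

The fallback uses known chemistry and makes the same two bonds one after the other. It sets out from bromophenol 8 and keto ester 16 and comes back to the route at 22. Keto ester 16 is reduced with the enantiomeric catalyst RuCl(p-cymene)[(R,R)-TsDPEN] to methyl (3R)-3-hydroxy-3-[4-(methoxymethoxy)phenyl]propanoate F1. This is converted with MeNHOMe·HCl and i-PrMgCl into the Weinreb amide (3R)-3-hydroxy-N-methoxy-3-[4-(methoxymethoxy)phenyl]-N-methylpropanamide F2. Mitsunobu etherification of 8 with F2 (PPh3, DIAD, toluene, 0 °C) forms O1–C8a with inversion. It gives (3S)-3-[2-bromo-5-methoxy-3-(methoxymethoxy)-4,6-bis(3-methylbut-2-en-1-yl)phenoxy]-N-methoxy-3-[4-(methoxymethoxy)phenyl]-N-methylpropanamide F3. Bromine–lithium exchange (t-BuLi, THF, −95 °C) and Parham-type cycliacylation of the C4a aryllithium on the amide then form C4a–C4 and deliver 22.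

**2. Step 1.** Alkylation may run on to a second prenylation at an already substituted carbon with loss of aromaticity. O-alkylation and incomplete conversion may also compete.

The fallback replaces phenoxide alkylation by cross-coupling. It sets out from 1 and comes back at 4. Selective 4-O-methylation of 1 (Me2SO4, K2CO3, acetone) gives methyl 2,6-dihydroxy-4-methoxybenzoate F4. Double iodination of the two free positions (NIS, MeCN, 0 °C) gives methyl 2,6-dihydroxy-3,5-diiodo-4-methoxybenzoate F5. A double Stille coupling with tributyl(3-methylbut-2-en-1-yl)stannane (Pd(PPh3)4, DMF, 80 °C) gives 4.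

**3. Step 5.** The electrophilic bromine may attack the prenyl double bonds, followed by bromoetherification through the neighbouring phenol.

The fallback avoids any electrophilic halogen and installs silicon by directed ortho-metalation. It sets out from phenol 7 and comes back at 12, bypassing steps 5 to 7. Addition of 7 to isopropyl isocyanate (Et3N cat., CH2Cl2) gives 3-methoxy-5-(methoxymethoxy)-2,4-bis(3-methylbut-2-en-1-yl)phenyl N-(propan-2-yl)carbamate F6. Ortho-lithiation between the carbamate and the OMOM group follows (TBSOTf and TMEDA for temporary N-protection, then n-BuLi/TMEDA at −78 °C, then TMSCl, aq NaHCO3 work-up). It gives 3-methoxy-5-(methoxymethoxy)-2,4-bis(3-methylbut-2-en-1-yl)-6-(trimethylsilyl)phenyl N-(propan-2-yl)carbamate F7. Base-induced carbamate cleavage and triflation in one flask (Et2NH, DBU, MeCN, 40 °C, then PhNTf2) gives 12.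

## Further compounds

F1 | step 12 | methyl (3R)-3-hydroxy-3-[4-(methoxymethoxy)phenyl]propanoate | COC(=O)C[C@@H](O)c1ccc(OCOC)cc1
F2 | step 12 | (3R)-3-hydroxy-N-methoxy-3-[4-(methoxymethoxy)phenyl]-N-methylpropanamide | CON(C)C(=O)C[C@@H](O)c1ccc(OCOC)cc1
F3 | step 12 | (3S)-3-[2-bromo-5-methoxy-3-(methoxymethoxy)-4,6-bis(3-methylbut-2-en-1-yl)phenoxy]-N-methoxy-3-[4-(methoxymethoxy)phenyl]-N-methylpropanamide | CON(C)C(=O)C[C@H](Oc1c(Br)c(OCOC)c(CC=C(C)C)c(OC)c1CC=C(C)C)c1ccc(OCOC)cc1
F4 | step 1 | methyl 2,6-dihydroxy-4-methoxybenzoate | COC(=O)c1c(O)cc(OC)cc1O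
F5 | step 1 | methyl 2,6-dihydroxy-3,5-diiodo-4-methoxybenzoate | COC(=O)c1c(O)c(I)c(OC)c(I)c1O
F6 | step 5 | 3-methoxy-5-(methoxymethoxy)-2,4-bis(3-methylbut-2-en-1-yl)phenyl N-(propan-2-yl)carbamate | CC(C)NC(=O)Oc1cc(OCOC)c(CC=C(C)C)c(OC)c1CC=C(C)C
F7 | step 5 | 3-methoxy-5-(methoxymethoxy)-2,4-bis(3-methylbut-2-en-1-yl)-6-(trimethylsilyl)phenyl N-(propan-2-yl)carbamate | CC(C)NC(=O)Oc1c([Si](C)(C)C)c(OCOC)c(CC=C(C)C)c(OC)c1CC=C(C)C
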